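The target is an arylglycerol β-aryl ether. The C7 hydroxyl beside ring A and the C9 hydroxymethyl group on C8 form a benzylic 1,3-diol along C7–C8–C9, which is read as an opened 4-aryl-5-aryloxy-1,3-dioxane. The plan rests on disconnecting C8–C9 and C7–O back to an E styryl aryl ether (ring A–C7=C8–O–ring B) and two formaldehyde units. One catalytic asymmetric Prins cyclisation should form both bonds, the dioxane ring and both stereocentres (7R,8S, erythro), and leave the diol masked. Its precursor is the 4-O-benzyl guaiacyl vinyl ether of methyl syringate; the ester later becomes the hydroxyacetyl group.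

Key step: step 3

Remark: atoms carry neolignan numbers (C7 benzylic on ring A, C8 bearing the ring B ether oxygen, C9 the hydroxymethyl carbon); the sense of induction of the chiral acid cannot be predicted for this substrate, so the catalyst antipode (both come from (R)- or (S)-BINOL) that leads to the (4R,5S) dioxane is assumed.

Step 1
Reactants: 1 4-(benzyloxy)-3-methoxybenzaldehyde (O-benzylvanillin)
Product: 2 (E)-1-(benzyloxy)-4-(2-iodoethenyl)-2-methoxybenzene
Conditions: CHI3 (2 equiv), CrCl2 (6 equiv), 1,4-dioxane/THF 6:1, 0 °C to rt, dark; E isomer recrystallised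
Reagents that add atoms: iodoform, IC(I)I
Why: Takai olefination, in which the geminal dichromium carbenoid from iodoform and divalent chromium adds to the aldehyde and eliminates the chromium-bound oxygen from an anti-periplanar arrangement that favours the E iodoalkene with aromatic aldehydes; the benzyl and methyl ethers are inert to CrCl2.

Step 2
Reactants: 2 (E)-1-(benzyloxy)-4-(2-iodoethenyl)-2-methoxybenzene; 3 methyl 4-hydroxy-3,5-dimethoxybenzoate (methyl syringate)
Product: 4 methyl 4-{[(E)-2-(4-benzyloxy-3-methoxyphenyl)ethenyl]oxy}-3,5-dimethoxybenzoate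
Conditions: CuI (10 mol %), N,N-dimethylglycine hydrochloride (30 mol %), Cs2CO3 (2.5 equiv), 1,4-dioxane, 80 °C, argon, dark
Reagents that add atoms: none
Why: Ullmann-type C–O coupling, in which monovalent copper with the amino acid ligand activates the alkenyl C–I bond and the cesium phenoxide of 3 is vinylated with retention of the E geometry; the iodide is used so that the hindered, acceptor-bearing phenol couples at moderate temperature without touching the ester.

Step 3
Reactants: 4 methyl 4-{[(E)-2-(4-benzyloxy-3-methoxyphenyl)ethenyl]oxy}-3,5-dimethoxybenzoate; 5 formaldehyde (two units incorporated, charged as paraformaldehyde)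
Product: 6 methyl 4-{[(4R,5S)-4-(4-benzyloxy-3-methoxyphenyl)-1,3-dioxan-5-yl]oxy}-3,5-dimethoxybenzoate (trans)
Conditions: (CH2O)n (5 equiv), confined imidodiphosphorimidate acid HN[P(=NSO2CF3)(O2C20H10Ar2)]2 built from 3,3'-Ar2-BINOL, Ar = 3,5-(CF3)2C6H3 as first choice (5 mol %), 5 Å MS, CHCl3/cyclohexane, −20 °C
Reagents that add atoms: none
Why: Proposed new method: the confined acid protonates formaldehyde in its chiral pocket, the E alkene of 4 attacks it through C8 to make the C8–C9 bond, the resulting 4-benzyloxybenzylic (quinone-methide-like) cation at C7 is captured by the oxygen of the hemiformal that O9 forms with the second formaldehyde unit, making the C7–O bond, and the proton returns to the catalyst; the closest known reaction types are the imidodiphosphorimidate-catalysed asymmetric Prins reaction of styrenes with paraformaldehyde to 4-aryl-1,3-dioxanes and the classical acid Prins reaction of anethole, while the reverse event, loss of formaldehyde from the C7 cation of arylglycerol β-aryl ethers to give styryl aryl ethers, is a known acidolysis pathway. The one ring formed, the 1,3-dioxane, closes 6-exo-trig by attack of the hemiformal oxygen on C7, exo to the quinoid C7=C1 bond of ring A. C8 (S) is set in the C–C bond-forming event by the alkene face that the chiral counter-anion leaves open, so that the antipode of the catalyst decides the absolute series. C7 (R) is set relative to C8, because closure through a chair places aryl and aryloxy both equatorial (trans, the erythro diol), the same result as suprafacial addition across the E alkene. The step needs bond formation at C8 and not at C7, one alkene face and trans closure: the para-alkoxy donor of ring A should stabilise charge at C7 better than an aryloxy oxygen attached to the ester-bearing, electron-poor ring B, the confined anion secures the face, and the diequatorial chair secures trans. The weakly basic ester should neither bind the catalyst nor react, and molecular sieves keep water from hydrolysing the enol ether.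

Step 4
Reactants: 6 methyl 4-{[(4R,5S)-4-(4-benzyloxy-3-methoxyphenyl)-1,3-dioxan-5-yl]oxy}-3,5-dimethoxybenzoate
Product: 8 1-(4-{[(4R,5S)-4-(4-benzyloxy-3-methoxyphenyl)-1,3-dioxan-5-yl]oxy}-3,5-dimethoxyphenyl)-2-chloroethan-1-one, via lithium hemiketal alkoxide 7 (not isolated)
Conditions: ICH2Cl (3 equiv), MeLi·LiBr (2.5 equiv, slow addition), THF, −78 °C; AcOH quench at −78 °C
Reagents that add atoms: chloroiodomethane, ClCI
Why: Halomethyllithium homologation of an ester, in which chloromethyllithium made by iodine–lithium exchange in the presence of 6 adds only once because the lithium hemiketal 7 persists at −78 °C and collapses to the chloromethyl ketone on acidic quench; the acetal, the ethers and both stereocentres are not touched by the cold organolithium.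

Step 5
Reactants: 8 1-(4-{[(4R,5S)-4-(4-benzyloxy-3-methoxyphenyl)-1,3-dioxan-5-yl]oxy}-3,5-dimethoxyphenyl)-2-chloroethan-1-one
Product: 10 1-(4-{[(4R,5S)-4-(4-benzyloxy-3-methoxyphenyl)-1,3-dioxan-5-yl]oxy}-3,5-dimethoxyphenyl)-2-hydroxyethan-1-one, via formate ester 9 (not isolated)
Conditions: HCO2K (4 equiv), MeOH, 65 °C, N2
Reagents that add atoms: potassium formate, [K+].[O-]C=O
Why: SN2 displacement of the activated α-chloro ketone by formate and methanolysis of the formate ester in the same flask (the classical phenacyl halide to ketol conversion) under near-neutral conditions that leave the dioxane, the ethers and both stereocentres alone.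

Step 6
Reactants: 10 1-(4-{[(4R,5S)-4-(4-benzyloxy-3-methoxyphenyl)-1,3-dioxan-5-yl]oxy}-3,5-dimethoxyphenyl)-2-hydroxyethan-1-one
Product: 12 1-(4-{[(1R,2S)-1-(4-benzyloxy-3-methoxyphenyl)-1,3-dihydroxypropan-2-yl]oxy}-3,5-dimethoxyphenyl)-2-hydroxyethan-1-one, via silylated pyridinium salt 11 (not isolated)
Conditions: Me3SiOTf (5 equiv), 2,2'-bipyridyl (7 equiv), CH2Cl2, 0 °C to rt; then H2O, rt
Reagents that add atoms: none
Why: Silyl triflate–pyridine opening of a methylene acetal, in which the buffered silylating complex activates the less hindered acetal oxygen (O9), bipyridyl attacks the acetal carbon to give pyridinium-methyl ether 11 and water then hydrolyses it together with the silyl ethers, so that neither the C7–O nor the C8–O bond is broken and the configuration is kept; this reagent is preferred because stronger boron halide Lewis acids would also attack the 4-alkoxybenzylic C7–O bond.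

Step 7
Reactants: 12 1-(4-{[(1R,2S)-1-(4-benzyloxy-3-methoxyphenyl)-1,3-dihydroxypropan-2-yl]oxy}-3,5-dimethoxyphenyl)-2-hydroxyethan-1-one
Product: 13 2-hydroxy-1-(4-{[(1R,2S)-1,3-dihydroxy-1-(4-hydroxy-3-methoxyphenyl)propan-2-yl]oxy}-3,5-dimethoxyphenyl)ethan-1-one (target)
Conditions: H2 (1 atm), 10% Pd/C, EtOAc, rt, stopped at full conversion
Reagents that add atoms: none
Why: Catalytic hydrogenolysis of the aryl benzyl ether over palladium on carbon, which under neutral conditions should be much faster than reduction of the aryl ketone or hydrogenolysis of the secondary benzylic hydroxyl, and which involves no stereocentre.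

Compound list
1 | 4-(benzyloxy)-3-methoxybenzaldehyde | COc1cc(C=O)ccc1OCc1ccccc1 | starting material
2 | (E)-1-(benzyloxy)-4-(2-iodoethenyl)-2-methoxybenzene | COc1cc(/C=C/I)ccc1OCc1ccccc1 | intermediate
3 | methyl 4-hydroxy-3,5-dimethoxybenzoate (methyl syringate) | COC(=O)c1cc(OC)c(O)c(OC)c1 | starting material
4 | methyl 4-{[(E)-2-(4-benzyloxy-3-methoxyphenyl)ethenyl]oxy}-3,5-dimethoxybenzoate | COc1cc(/C=C/Oc2c(OC)cc(C(=O)OC)cc2OC)ccc1OCc1ccccc1 | intermediate
5 | formaldehyde (charged as paraformaldehyde) | C=O | starting material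
6 | methyl 4-{[(4R,5S)-4-(4-benzyloxy-3-methoxyphenyl)-1,3-dioxan-5-yl]oxy}-3,5-dimethoxybenzoate | COc1cc([C@H]2OCOC[C@@H]2Oc3c(OC)cc(C(=O)OC)cc3OC)ccc1OCc4ccccc4 | intermediate
7 | lithium hemiketal alkoxide from addition of chloromethyllithium to the ester of 6 (new carbinol centre undefined) | COc1cc([C@H]2OCOC[C@@H]2Oc3c(OC)cc(C([O-])(OC)CCl)cc3OC)ccc1OCc4ccccc4.[Li+] | intermediate
8 | 1-(4-{[(4R,5S)-4-(4-benzyloxy-3-methoxyphenyl)-1,3-dioxan-5-yl]oxy}-3,5-dimethoxyphenyl)-2-chloroethan-1-one | COc1cc([C@H]2OCOC[C@@H]2Oc3c(OC)cc(C(=O)CCl)cc3OC)ccc1OCc4ccccc4 | intermediate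
9 | 2-(4-{[(4R,5S)-4-(4-benzyloxy-3-methoxyphenyl)-1,3-dioxan-5-yl]oxy}-3,5-dimethoxyphenyl)-2-oxoethyl formate | COc1cc([C@H]2OCOC[C@@H]2Oc3c(OC)cc(C(=O)COC=O)cc3OC)ccc1OCc4ccccc4 | intermediate
10 | 1-(4-{[(4R,5S)-4-(4-benzyloxy-3-methoxyphenyl)-1,3-dioxan-5-yl]oxy}-3,5-dimethoxyphenyl)-2-hydroxyethan-1-one | COc1cc([C@H]2OCOC[C@@H]2Oc3c(OC)cc(C(=O)CO)cc3OC)ccc1OCc4ccccc4 | intermediate
11 | (7R,8S) ring-opened salt: O7 2,2'-bipyridin-1-ium-1-ylmethyl ether, O9 and ketol trimethylsilyl ethers, triflate (drawn with the pyridinium-methyl group on O7) | COc1cc([C@@H](OC[n+]2ccccc2-c3ccccn3)[C@H](CO[Si](C)(C)C)Oc4c(OC)cc(C(=O)CO[Si](C)(C)C)cc4OC)ccc1OCc5ccccc5.[O-]S(=O)(=O)C(F)(F)F | intermediate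
12 | 1-(4-{[(1R,2S)-1-(4-benzyloxy-3-methoxyphenyl)-1,3-dihydroxypropan-2-yl]oxy}-3,5-dimethoxyphenyl)-2-hydroxyethan-1-one | COc1cc([C@@H](O)[C@H](CO)Oc2c(OC)cc(C(=O)CO)cc2OC)ccc1OCc3ccccc3 | intermediate
13 | 2-hydroxy-1-(4-{[(1R,2S)-1,3-dihydroxy-1-(4-hydroxy-3-methoxyphenyl)propan-2-yl]oxy}-3,5-dimethoxyphenyl)ethan-1-one | COc1cc([C@@H](O)[C@H](CO)Oc2c(OC)cc(C(=O)CO)cc2OC)ccc1O | target

Total step count: 7
Longest linear sequence: 7 steps (1 to 13); 3 and 5 are purchased.

Steps most likely to fail

1. Step 3 (the proposed new method). The C–C bond may form at C7 instead of C8 (oxygen-directed attack through the aryloxy-carbenium ion). Facial selectivity in the ion pair may be poor. The enol ether may hydrolyse or oligomerise under the acid, and ring A may be hydroxymethylated. The fallback uses known chemistry, sets out from 3 and 1 and returns at 6.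
   - Phenol 3 is alkylated with (R)-4-benzyl-3-(chloroacetyl)oxazolidin-2-one (K2CO3, acetone) to give aryloxyacetyl imide F1.
   - The dibutylboron enolate of F1 (Bu2BOTf, iPr2NEt, CH2Cl2, −78 °C) adds to aldehyde 1 in an Evans syn aldol reaction to give threo adduct F2.
   - Mitsunobu inversion at benzylic C7 (4-nitrobenzoic acid, PPh3, DIAD, THF) gives erythro nitrobenzoate F3.
   - NaBH4 in THF/water removes the auxiliary reductively and spares the methyl benzoate, giving primary alcohol F4.
   - K2CO3 in methanol cleaves the nitrobenzoate to give diol ester F5 with the (7R,8S) configuration.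
   - CH2Br2 and NaH in DMF close the methylene acetal to 6.

2. Step 6. The ketol may compete for the silyl triflate (silylation, enol silane formation) so that opening of the dioxane stalls. Longer exposure may ionise the C7–O bond of the opened product and erode the C7 configuration. The fallback sets out from 6 and returns at 12.
   - The acetal is opened one stage earlier, on ester 6, under the conditions of step 6, where no ketone or hydroxyl competes, to give diol ester F5.
   - 2,2-Dimethoxypropane with pyridinium tosylate gives acetonide F6.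
   - The operations of steps 4 and 5 convert F6 into chloromethyl ketone F7 and then ketol F8.
   - 80% aqueous acetic acid at rt removes the acetonide to give 12.

3. Step 2. C–O coupling of the doubly ortho-substituted, acceptor-bearing phenoxide may be slow, so that the iodoalkene is lost by dehydrohalogenation or homocoupling and the alkene geometry is partly scrambled. The fallback sets out from 3 and returns at 4.
   - Phenol 3 is alkylated with 2-bromo-1-(4-benzyloxy-3-methoxyphenyl)ethan-1-one (K2CO3, acetone) to give aryloxy ketone F9.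
   - NaBH4 in methanol gives racemic alcohol F10, whose stereocentre disappears in the next operation.
   - Dehydration with the Burgess reagent (toluene, 60 °C) gives 4.
   - Any Z isomer is equilibrated toward E with catalytic iodine and removed by crystallisation.

Further compounds
F1 | step 3 | (R)-4-benzyl-3-{[4-(methoxycarbonyl)-2,6-dimethoxyphenoxy]acetyl}oxazolidin-2-one | COC(=O)c1cc(OC)c(OCC(=O)N2[C@H](Cc3ccccc3)COC2=O)c(OC)c1
F2 | step 3 | (R)-4-benzyl-3-[(2R,3S)-3-(4-benzyloxy-3-methoxyphenyl)-3-hydroxy-2-(4-methoxycarbonyl-2,6-dimethoxyphenoxy)propanoyl]oxazolidin-2-one | COc1cc([C@H](O)[C@@H](Oc2c(OC)cc(C(=O)OC)cc2OC)C(=O)N3[C@H](Cc4ccccc4)COC3=O)ccc1OCc5ccccc5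
F3 | step 3 | (R)-4-benzyl-3-[(2R,3R)-3-(4-benzyloxy-3-methoxyphenyl)-2-(4-methoxycarbonyl-2,6-dimethoxyphenoxy)-3-(4-nitrobenzoyloxy)propanoyl]oxazolidin-2-one | COc1cc([C@@H](OC(=O)c2ccc([N+](=O)[O-])cc2)[C@@H](Oc3c(OC)cc(C(=O)OC)cc3OC)C(=O)N4[C@H](Cc5ccccc5)COC4=O)ccc1OCc6ccccc6
F4 | step 3 | methyl 4-{[(1R,2S)-1-(4-benzyloxy-3-methoxyphenyl)-3-hydroxy-1-(4-nitrobenzoyloxy)propan-2-yl]oxy}-3,5-dimethoxybenzoate | COc1cc([C@@H](OC(=O)c2ccc([N+](=O)[O-])cc2)[C@@H](Oc3c(OC)cc(C(=O)OC)cc3OC)CO)ccc1OCc4ccccc4
F5 | step 3 | methyl 4-{[(1R,2S)-1-(4-benzyloxy-3-methoxyphenyl)-1,3-dihydroxypropan-2-yl]oxy}-3,5-dimethoxybenzoate | COc1cc([C@@H](O)[C@H](CO)Oc2c(OC)cc(C(=O)OC)cc2OC)ccc1OCc3ccccc3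
F6 | step 6 | methyl 4-{[(4R,5S)-4-(4-benzyloxy-3-methoxyphenyl)-2,2-dimethyl-1,3-dioxan-5-yl]oxy}-3,5-dimethoxybenzoate | COc1cc([C@H]2OC(C)(C)OC[C@@H]2Oc3c(OC)cc(C(=O)OC)cc3OC)ccc1OCc4ccccc4
F7 | step 6 | 1-(4-{[(4R,5S)-4-(4-benzyloxy-3-methoxyphenyl)-2,2-dimethyl-1,3-dioxan-5-yl]oxy}-3,5-dimethoxyphenyl)-2-chloroethan-1-one | COc1cc([C@H]2OC(C)(C)OC[C@@H]2Oc3c(OC)cc(C(=O)CCl)cc3OC)ccc1OCc4ccccc4
F8 | step 6 | 1-(4-{[(4R,5S)-4-(4-benzyloxy-3-methoxyphenyl)-2,2-dimethyl-1,3-dioxan-5-yl]oxy}-3,5-dimethoxyphenyl)-2-hydroxyethan-1-one | COc1cc([C@H]2OC(C)(C)OC[C@@H]2Oc3c(OC)cc(C(=O)CO)cc3OC)ccc1OCc4ccccc4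
F9 | step 2 | methyl 4-[2-(4-benzyloxy-3-methoxyphenyl)-2-oxoethoxy]-3,5-dimethoxybenzoate | COc1cc(C(=O)COc2c(OC)cc(C(=O)OC)cc2OC)ccc1OCc3ccccc3
F10 | step 2 | methyl 4-[2-(4-benzyloxy-3-methoxyphenyl)-2-hydroxyethoxy]-3,5-dimethoxybenzoate (racemic) | COc1cc(C(O)COc2c(OC)cc(C(=O)OC)cc2OC)ccc1OCc3ccccc3
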